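- Time first: in the beta run Z reads 40.1% at 0.833 d and 39.9% at 10.0 d, a gap inside the scatter. The asked 8.0 d comes later than that first reading, so I treat the flask as a plateau and average the readings of each run.

| flask | G | E | remark | time |
|---|---|---|---|---|
| delta | 0.020 M (fed, over 5.0 h) | 4 mM | run made earlier |  |
| beta | 0.020 M (fed, over 5.0 h) | 9 mM | run made earlier |  |
| epsilon | 0.030 M (fed, over 5.0 h) | 6 mM | run made earlier |  |
| flask | 0.020 M (fed, over 5.0 h) | 6.00 mM |  | 8.0 d |

| run | time / d | Z / % | L / % |
|---|---|---|---|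
| delta | 2.50 | 43.2 | 31.6 |
| delta | 5.00 | 42.9 | 31.6 |
| delta | 8.00 | 42.9 | 30.8 |
| delta | 10.0 | 42.7 | 30.9 |
| beta | 0.833 | 40.1 | 29.2 |
| beta | 1.67 | 40.2 | 29.2 |
| beta | 4.00 | 40.9 | 28.5 |
| beta | 10.0 | 39.9 | 28.9 |
| epsilon | 0.833 | 34.9 | 33.0 |
| epsilon | 1.67 | 35.4 | 34.1 |
| epsilon | 4.00 | 35.9 | 34.0 |
| epsilon | 10.0 | 35.1 | 33.4 |

(scatter of a reading: 0.5 percentage points)

- Z at 8.0 d, in percent of the G charged
- L at 8.0 d, in percent of the G charged

- percent here means G units held: one L counts as two
- a reading or a percentage of Z counts all its forms, free or not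

- Delta and beta have the G charge and feed of the flask and lie on either side of its E. I assume that Z and L fall steadily with E, so the delta averages give my upper bound: Z 42.9%, L 31.2%.
- On the same assumption, the beta averages give my lower bound: Z 40.3%, L 28.9%.
- To tighten the bracket, I draw a straight line between the two Z averages. Its slope, read off these scattered averages with the G charge and feed held, is s = 0.00530 mM⁻¹, the E price of Z: the fraction of the charged G that Z gives up per mM of E.
- The flask holds 2.00 mM more E than delta, so I reckon Z at 41.9%, and a second line, between the two L averages, gives L 30.3%.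
- The forecast, which says “it sits between them in E”, gives Z 41.7% (40.4% to 43.2%) and L 30.2% (29.2% to 31.3%), and both central values lie inside my bracket.
- The flask gives Z 42.1% and L 30.2%, also inside the bracket.

    G → Z (k = 5.20 × 10⁻⁵ s⁻¹)
    2 G → L (k = 0.00390 M⁻¹ s⁻¹)
    G + L → D (k = 0.00190 M⁻¹ s⁻¹)
    J ⇌ Z, rate k4*(cs4 - [Z]) while solid is left; crystals form when [Z] > cs4 (solubility = 10.0 mM, k = 0.00470 s⁻¹)
    G + Z → Q (k = 0.00110 M⁻¹ s⁻¹)
    G + E → X (k = 0.00220 M⁻¹ s⁻¹)

- In the flask at 0.191 d, G goes to Z faster than it goes to X, with half-lives by these steps of 0.15 d and 0.74 d. Up to 8.0 d the net turnovers are 46.4% and 9.73% of the G charged, and G, the limiting reagent, has 0% left. Carried to the same flask with more E, s says that moving Z by 5 points takes E to 15.4 mM, and the simulated flask has moved that far at 16.8 mM.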